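**Compound numbers used throughout** (full list after the steps): 1 O‑benzylisovanillin; 2 triethyl phosphonoacetate; 3 cinnamate ester; 4 cinnamyl alcohol; 5 propargyl bromide; 6 sodium alkoxide of 4; 7 enyne ether; 8 alkenylgold intermediate; 9 methylidene‑oxolane carbinol; 10 5‑bromo‑2‑methoxyphenol; 11 its benzyl ether; 12 bis‑boryl intermediate; 13 dibenzyl ether of the target; 14 target.

**Atom labels:** oxolane ring O1, C2, C3, C4, C5. Ca is the carbinol carbon on C3 (OH, aryl ring A). Cb is the methylene on C4 (aryl ring B).

## Analysis of the target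

The target is a 9,9′‑epoxylignan: an oxolane ring that is unsubstituted at C2 and C5, with C3 carrying Ca(OH)(ring A) and C4 carrying CbH2(ring B); both rings are 3‑hydroxy‑4‑methoxyphenyl. There are three contiguous stereocentres, Ca (S), C3 (S) and C4 (R). Reading the SMILES in three dimensions shows the two ring substituents to be cis. The Ca/C3 pair has the relative configuration that results when C4 and OH are added anti across an (E)‑Ca=C3 styrene double bond. The cis‑3,4 arrangement is the less stable one and cannot be corrected late, because no ring centre is epimerizable once carbonyl groups are absent. The Ca configuration is also not the one expected from the usual 1,2‑induction model for hydride delivery to a C3 aroyl group, nor from reagent approach to the convex face of a bicyclic lactone template. The sensitive groups are the secondary para‑methoxybenzylic alcohol (ionization under acid, hydrogenolysis), the two phenols and the electron‑rich arenes. The feature that invites the strategy is this: C3 is flanked by the ring bond C3–C4 and by the benzylic Ca–OH, which is the pattern of a 1,2‑carbohydroxylation of a cinnamyl unit. C4 carries only H and Cb besides its ring bonds, so it can be sp2 (exocyclic C4=Cb) in a precursor. O1 is one CH2 away from both C3 and C4. Together these atoms are the retron of a hydroxycyclization of an allyl propargyl ether, in which the bond formed is C3–C4, the 8–8′ bond of the lignan.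

## Retrosynthetic reasoning

**14 ⇒ 13.** The two phenols are unmasked last by cutting the two O–benzyl bonds. Benzyl is chosen because 1 is sold with it in place and because its removal needs neither acid nor fluoride next to the acid‑labile Ca–OH.

**13 ⇒ 9 + 11.** The bonds cut are Cb–C(ring B) and C4–H. In the forward sense a bulky dialkylborane adds to the exocyclic C4=Cb alkene of 9 from the face anti to the large C3 substituent, which places Cb cis to it. The resulting intermediate 12 is cross‑coupled with 11. This sets C4 in the cis sense by kinetic approach, where the ring offers no thermodynamic handle. Ring B arrives in one piece, and no carbonyl group ever sits next to a ring stereocentre, so cis cannot leak to trans.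

**9 ⇒ 7 (key disconnection).** The bonds cut are C3–C4 and Ca–O, which opens the oxolane to the achiral, acyclic enyne 7. The cut is made here because one catalytic operation then closes the ring, forms the 8–8′ bond, installs the hydroxyl and sets Ca and C3 together. The forward reaction has to add the alkyne carbon and the oxygen anti across the E alkene (relative configuration), under control of a chiral catalyst (absolute configuration), in a 5‑exo‑dig sense, passing through alkenylgold 8.

**7 ⇒ 4 + 5.** The ether bond O1–C5 is cut. The allylic alkoxide 6 of 4 displaces bromide from 5. The reverse polarity is avoided because a para‑alkoxycinnamyl halide ionizes too easily.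

**4 ⇒ 3 ⇒ 1 + 2.** The Ca=C3 double bond is made by olefination of 1 with 2, which fixes the E geometry that the key step translates into the Ca/C3 configuration. Ester reduction gives 4.

**11 ⇒ 10.** O‑Benzylation of 10 gives ring B with the same protecting group as ring A.

## Alternatives that were turned down

**Alternative 1:** The textbook disconnection cuts Ca–C3 as an aldol bond. The enolate of the β‑benzyl lactone A1 would add to aldehyde 1 to give A2, followed by lactone reduction and ring closure. It was turned down because the enolate of A1 is attacked anti to the neighbouring benzyl group, so A2 is 3,4‑trans by mechanism, the opposite of the cis target, and neither centre can be inverted later. A1 is itself chiral and needs its own asymmetric synthesis. The aldol step gives little control at Ca. Closing the oxolane next to a para‑methoxybenzylic alcohol invites competing benzylic etherification.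

**Alternative 2:** A (3+2) cycloaddition of a nonstabilized formaldehyde‑type carbonyl ylide (O1 with C2 and C5) to the enantioenriched butenolide A3 would close the oxolane in one step and give the cis‑fused lactone A4. The ring and three stereocentres would arise together. It was turned down because the ylide must approach A3 on the face opposite to the aryl group. A4 therefore carries the aryl group on the convex face, whereas the target corresponds to the concave arrangement: Ca would be epimeric. Inversion at a para‑methoxybenzylic carbinol is unreliable. In addition the lactone carbonyl of A4 (Cb) would have to be turned into CH2–aryl by reduction, differentiation of two hydroxyls, activation and an sp3–sp2 coupling, at least five further steps.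

**Alternative 3:** Desymmetrization of the meso anhydride A5 by catalytic enantioselective addition of an arylzinc reagent would form the Ca–aryl bond and give the cis keto acid A6, fixing C3 and C4 in the absolute sense. It was turned down because this key step closes no ring and forms none of the ring bonds, and A5 must first be made. Both centres of A6 are α to carbonyl groups and cis, and they would drift to trans under the conditions that follow. Hydride reduction of the aroyl group under 1,2‑induction is predicted to give the wrong Ca epimer. The carboxyl carbon would have to become Cb–aryl through a second aryl ketone and a deoxygenation that spares the benzylic alcohol. The route would be clearly longer.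

Key step: step 4

Assumption: 1, 2, 5 and 10 are purchased; in step 4 whichever enantiomer of the diphosphine delivers the (S,S) series is taken.

## Route

Step 1
Reactants: 1 3‑(benzyloxy)‑4‑methoxybenzaldehyde; 2 triethyl phosphonoacetate
Product: 3 ethyl (2E)‑3‑[3‑(benzyloxy)‑4‑methoxyphenyl]prop‑2‑enoate
Conditions: LiCl (1.2 equiv), DBU (1.1 equiv), MeCN, 23 °C
Reagents that add atoms: none
Why: Horner–Wadsworth–Emmons olefination with a stabilized phosphonate should give the E‑configured cinnamate; the benzyl ether is inert to the mild amine base and no stereocentre is formed.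

Step 2
Reactants: 3 ethyl (2E)‑3‑[3‑(benzyloxy)‑4‑methoxyphenyl]prop‑2‑enoate
Product: 4 (2E)‑3‑[3‑(benzyloxy)‑4‑methoxyphenyl]prop‑2‑en‑1‑ol
Conditions: i‑Bu2AlH (2.5 equiv), CH2Cl2, −78 to 0 °C
Reagents that add atoms: none
Why: 1,2‑Reduction of the conjugated ester by the aluminium hydride at low temperature should give the allylic alcohol without touching the alkene or the benzyl ether; the E geometry is retained.

Step 3
Reactants: 4 (2E)‑3‑[3‑(benzyloxy)‑4‑methoxyphenyl]prop‑2‑en‑1‑ol; 5 3‑bromoprop‑1‑yne
Product: 7 2‑(benzyloxy)‑1‑methoxy‑4‑[(1E)‑3‑(prop‑2‑yn‑1‑yloxy)prop‑1‑en‑1‑yl]benzene, via sodium alkoxide 6 (not isolated)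
Conditions: NaH (1.2 equiv), THF, 0 °C; then 5, 0 to 23 °C
Reagents that add atoms: none
Why: Williamson ether synthesis: the primary allylic alkoxide 6 displaces bromide from the unhindered propargylic carbon of 5 in an SN2 reaction; low temperature keeps the propargyl ether from isomerizing to the allenyl ether.

Step 4
Reactants: 7 2‑(benzyloxy)‑1‑methoxy‑4‑[(1E)‑3‑(prop‑2‑yn‑1‑yloxy)prop‑1‑en‑1‑yl]benzene
Product: 9 (S)‑[3‑(benzyloxy)‑4‑methoxyphenyl][(3S)‑4‑methylideneoxolan‑3‑yl]methanol, via alkenylgold intermediate 8 (not isolated)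
Conditions: [DTBM‑MeO‑BIPHEP](AuCl)2 (3 mol %, enantiomer giving (S,S)‑9), AgOTf (6 mol %), 1,4‑dioxane/H2O (6:1), 23 °C
Reagents that add atoms: water, O
Why: Hydroxycyclization of a 1,6‑enyne catalysed by a cationic monovalent gold complex, the closest known reaction type being the palladium‑, platinum‑ and gold‑catalysed hydroxy‑ and alkoxycyclizations of allyl propargyl ethers and related enynes, including cinnamyl ethers with electron‑rich aryl groups and enantioselective versions with diphosphine digold chlorides. The gold centre binds the terminal alkyne of 7, and the E‑styrene attacks the internal alkyne carbon anti to gold in a 5‑exo‑dig closure that forms C3–C4 and the oxolane ring. The positive charge that develops is shared between C4, C3 and Ca in a cyclopropyl‑gold‑carbene‑like arrangement stabilized by the para‑methoxy group of ring A, and water attacks Ca from the face opposite to C4, which gives alkenylgold 8. Protodeauration of 8 releases 9 and returns the catalyst. Because carbon and oxygen add anti across an E alkene, the Ca/C3 relative configuration (S,S or R,R, never S,R) is fixed by the alkene geometry alone. The absolute configuration at C3 is set by the chiral diphosphine (DTBM‑MeO‑BIPHEP = 6,6′‑dimethoxy‑2,2′‑bis[bis(3,5‑di‑tert‑butyl‑4‑methoxyphenyl)phosphino]‑1,1′‑biphenyl), which selects the enantiotopic alkene face in the C–C bond‑forming event, and Ca follows from it. The step needs 5‑exo over 6‑endo selectivity, secured by the terminal alkyne and by benzylic stabilization at Ca, and it needs cyclization to outrun alkyne hydration, secured by intramolecularity at room temperature; the alkyne terminus Cb becomes the exocyclic methylene that later carries ring B.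

Step 5
Reactants: 10 5‑bromo‑2‑methoxyphenol
Product: 11 2‑(benzyloxy)‑4‑bromo‑1‑methoxybenzene
Conditions: BnBr (1.1 equiv), K2CO3, DMF, 23 °C
Reagents that add atoms: benzyl bromide, BrCc1ccccc1
Why: Williamson O‑benzylation: the phenoxide displaces bromide from the benzylic carbon; the aryl bromide is untouched.

Step 6
Reactants: 9 (S)‑[3‑(benzyloxy)‑4‑methoxyphenyl][(3S)‑4‑methylideneoxolan‑3‑yl]methanol; 11 2‑(benzyloxy)‑4‑bromo‑1‑methoxybenzene
Product: 13 (S)‑[3‑(benzyloxy)‑4‑methoxyphenyl]{(3S,4R)‑4‑[3‑(benzyloxy)‑4‑methoxybenzyl]oxolan‑3‑yl}methanol, via bis(boryl) intermediate 12 (not isolated)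
Conditions: 9‑BBN‑H (2.5 equiv), THF, 0 to 23 °C; then 11, PdCl2(dppf) (5 mol %), 3 M aq NaOH, THF, 65 °C
Reagents that add atoms: none
Why: Hydroboration followed by B‑alkyl Suzuki–Miyaura coupling: the first equivalent of borane turns Ca–OH into a bulky O‑boryl ether, and the second adds boron to Cb and hydrogen to C4 from the face anti to the C3 substituent, so that Cb ends cis to it and C4 becomes R in 12. The coupling of 12 with 11 under zerovalent palladium catalysis forms the Cb–ring B bond without touching a stereocentre, and the aqueous base frees the hydroxyl.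

Step 7
Reactants: 13 (S)‑[3‑(benzyloxy)‑4‑methoxyphenyl]{(3S,4R)‑4‑[3‑(benzyloxy)‑4‑methoxybenzyl]oxolan‑3‑yl}methanol
Product: 14 (S)‑(3‑hydroxy‑4‑methoxyphenyl){(3S,4R)‑4‑[(3‑hydroxy‑4‑methoxyphenyl)methyl]oxolan‑3‑yl}methanol
Conditions: H2 (1 atm), 10% Pd/C, EtOAc/EtOH, 23 °C
Reagents that add atoms: none
Why: Catalytic hydrogenolysis of the two aryl benzyl ethers; in neutral solvent cleavage of the ArO–CH2Ph bonds should be much faster than cleavage of the secondary benzylic C–OH bond, and no stereocentre is involved.

## Compound list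

1 | 3‑(benzyloxy)‑4‑methoxybenzaldehyde | COc1ccc(C=O)cc1OCc1ccccc1 | starting material
2 | triethyl phosphonoacetate | CCOC(=O)CP(=O)(OCC)OCC | starting material
3 | ethyl (2E)‑3‑[3‑(benzyloxy)‑4‑methoxyphenyl]prop‑2‑enoate | CCOC(=O)/C=C/c1ccc(OC)c(OCc2ccccc2)c1 | intermediate
4 | (2E)‑3‑[3‑(benzyloxy)‑4‑methoxyphenyl]prop‑2‑en‑1‑ol | OC/C=C/c1ccc(OC)c(OCc2ccccc2)c1 | intermediate
5 | 3‑bromoprop‑1‑yne (propargyl bromide) | BrCC#C | starting material
6 | sodium (2E)‑3‑[3‑(benzyloxy)‑4‑methoxyphenyl]prop‑2‑en‑1‑olate (not isolated) | [Na+].[O-]C/C=C/c1ccc(OC)c(OCc2ccccc2)c1 | intermediate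
7 | 2‑(benzyloxy)‑1‑methoxy‑4‑[(1E)‑3‑(prop‑2‑yn‑1‑yloxy)prop‑1‑en‑1‑yl]benzene | C#CCOC/C=C/c1ccc(OC)c(OCc2ccccc2)c1 | intermediate
8 | {(Z)‑[(4S)‑4‑{(S)‑[3‑(benzyloxy)‑4‑methoxyphenyl](hydroxy)methyl}oxolan‑3‑ylidene]methyl}gold, phosphine ligand on gold not drawn (not isolated) | [Au]/C=C1\COC[C@H]1[C@H](O)c1ccc(OC)c(OCc2ccccc2)c1 | intermediate
9 | (S)‑[3‑(benzyloxy)‑4‑methoxyphenyl][(3S)‑4‑methylideneoxolan‑3‑yl]methanol | C=C1COC[C@H]1[C@H](O)c1ccc(OC)c(OCc2ccccc2)c1 | intermediate
10 | 5‑bromo‑2‑methoxyphenol | COc1ccc(Br)cc1O | starting material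
11 | 2‑(benzyloxy)‑4‑bromo‑1‑methoxybenzene | COc1ccc(Br)cc1OCc1ccccc1 | intermediate
12 | 9‑{[(3R,4S)‑4‑{(S)‑[3‑(benzyloxy)‑4‑methoxyphenyl][(9‑borabicyclo[3.3.1]nonan‑9‑yl)oxy]methyl}oxolan‑3‑yl]methyl}‑9‑borabicyclo[3.3.1]nonane (not isolated) | C(B1C2CCCC1CCC2)[C@H]1COC[C@H]1[C@H](OB1C2CCCC1CCC2)c1ccc(OC)c(OCc2ccccc2)c1 | intermediate
13 | (S)‑[3‑(benzyloxy)‑4‑methoxyphenyl]{(3S,4R)‑4‑[3‑(benzyloxy)‑4‑methoxybenzyl]oxolan‑3‑yl}methanol | COc1ccc(C[C@H]2COC[C@H]2[C@H](O)c2ccc(OC)c(OCc3ccccc3)c2)cc1OCc1ccccc1 | intermediate
14 | (S)‑(3‑hydroxy‑4‑methoxyphenyl){(3S,4R)‑4‑[(3‑hydroxy‑4‑methoxyphenyl)methyl]oxolan‑3‑yl}methanol | COc1ccc(C[C@H]2COC[C@H]2[C@H](O)c2ccc(OC)c(O)c2)cc1O | target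

## Step count and risks

Total step count: 7. Longest linear sequence: 6 (steps 1, 2, 3, 4, 6, 7); step 5 is a one‑step side branch.

**Step 4 (key step).** The most likely failure is insufficient enantiofacial discrimination. A linear two‑coordinate gold centre holds the chiral ligand far from the alkene face that is selected, so the enantiomeric excess of 9 may fall short of what a single enantiomer requires. A second failure would be partial loss of the anti stereospecificity at Ca, if the para‑methoxybenzylic cation becomes free before water is captured. Competing 6‑endo closure is a lesser concern with a terminal alkyne. The fallback gives up catalyst control and sets out from 7. Racemic hydroxycyclization with PdCl2 and P(C6H4‑3‑SO3Na)3 in aqueous dioxane at 80 °C, a divalent palladium system with direct precedent on cinnamyl propargyl ethers, should give 9 together with its enantiomer (R)‑[3‑(benzyloxy)‑4‑methoxyphenyl][(3R)‑4‑methylideneoxolan‑3‑yl]methanol F1. Acylation of the mixture with (2S)‑methoxy(phenyl)acetic acid (DCC, DMAP, CH2Cl2) should give the diastereomeric esters (S)‑[3‑(benzyloxy)‑4‑methoxyphenyl][(3S)‑4‑methylideneoxolan‑3‑yl]methyl (2S)‑methoxy(phenyl)acetate F2 and (R)‑[3‑(benzyloxy)‑4‑methoxyphenyl][(3R)‑4‑methylideneoxolan‑3‑yl]methyl (2S)‑methoxy(phenyl)acetate F3, to be separated by chromatography. Methanolysis of F2 (K2CO3, MeOH, 0 °C) comes back to the route at 9.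

**Step 6.** What may go wrong is incomplete facial discrimination in the hydroboration, which would give some trans isomer. Slow transmetalation of the β‑branched alkylborane, with protodeboronation taking over, is the second concern. The fallback changes how C4 and the Cb–aryl bond are made and sets out from 9. A Heck reaction of 9 with 11 (Pd2(dba)3, P(t‑Bu)3, Cy2NMe, dioxane, 80 °C) should give the benzylidene compound (S)‑[3‑(benzyloxy)‑4‑methoxyphenyl]{(3S,4Z)‑4‑[3‑(benzyloxy)‑4‑methoxybenzylidene]oxolan‑3‑yl}methanol F4. Hydrogenation of F4 over Pd/C should add hydrogen to the exocyclic alkene from the face anti to the C3 substituent and cleave both benzyl ethers in the same operation. This comes back to the route at 14.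

**Step 7.** What may go wrong is hydrogenolysis of the para‑methoxybenzylic Ca–OH bond in competition with O‑debenzylation, with loss of the hydroxyl group. The fallback masks the vulnerable group and sets out from 13. Silylation (TBSOTf, 2,6‑lutidine, CH2Cl2, −78 °C) should give tert‑butyl{(S)‑[3‑(benzyloxy)‑4‑methoxyphenyl][(3S,4R)‑4‑(3‑(benzyloxy)‑4‑methoxybenzyl)oxolan‑3‑yl]methoxy}dimethylsilane F5, whose hindered benzylic silyl ether resists hydrogenolysis. Hydrogenolysis (H2, Pd/C, EtOAc) should then give the bis‑phenol 5‑{[(3R,4S)‑4‑{(S)‑[(tert‑butyldimethylsilyl)oxy](3‑hydroxy‑4‑methoxyphenyl)methyl}oxolan‑3‑yl]methyl}‑2‑methoxyphenol F6. Desilylation (Bu4NF buffered with AcOH, THF, 0 °C) comes back to the route at 14.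

## Further compounds

F1 | step 4 | (R)‑[3‑(benzyloxy)‑4‑methoxyphenyl][(3R)‑4‑methylideneoxolan‑3‑yl]methanol | C=C1COC[C@@H]1[C@@H](O)c1ccc(OC)c(OCc2ccccc2)c1
F2 | step 4 | (S)‑[3‑(benzyloxy)‑4‑methoxyphenyl][(3S)‑4‑methylideneoxolan‑3‑yl]methyl (2S)‑methoxy(phenyl)acetate | C=C1COC[C@H]1[C@H](OC(=O)[C@@H](OC)c1ccccc1)c1ccc(OC)c(OCc2ccccc2)c1
F3 | step 4 | (R)‑[3‑(benzyloxy)‑4‑methoxyphenyl][(3R)‑4‑methylideneoxolan‑3‑yl]methyl (2S)‑methoxy(phenyl)acetate | C=C1COC[C@@H]1[C@@H](OC(=O)[C@@H](OC)c1ccccc1)c1ccc(OC)c(OCc2ccccc2)c1
F4 | step 6 | (S)‑[3‑(benzyloxy)‑4‑methoxyphenyl]{(3S,4Z)‑4‑[3‑(benzyloxy)‑4‑methoxybenzylidene]oxolan‑3‑yl}methanol | COc1ccc(/C=C2\COC[C@H]2[C@H](O)c2ccc(OC)c(OCc3ccccc3)c2)cc1OCc1ccccc1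
F5 | step 7 | tert‑butyl{(S)‑[3‑(benzyloxy)‑4‑methoxyphenyl][(3S,4R)‑4‑(3‑(benzyloxy)‑4‑methoxybenzyl)oxolan‑3‑yl]methoxy}dimethylsilane | COc1ccc(C[C@H]2COC[C@H]2[C@H](O[Si](C)(C)C(C)(C)C)c2ccc(OC)c(OCc3ccccc3)c2)cc1OCc1ccccc1
F6 | step 7 | 5‑{[(3R,4S)‑4‑{(S)‑[(tert‑butyldimethylsilyl)oxy](3‑hydroxy‑4‑methoxyphenyl)methyl}oxolan‑3‑yl]methyl}‑2‑methoxyphenol | COc1ccc(C[C@H]2COC[C@H]2[C@H](O[Si](C)(C)C(C)(C)C)c2ccc(OC)c(O)c2)cc1O
A1 | alternative 1 | (4R)‑4‑[3‑(benzyloxy)‑4‑methoxybenzyl]oxolan‑2‑one | COc1ccc(C[C@H]2COC(=O)C2)cc1OCc1ccccc1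
A2 | alternative 1 | (3S,4R)‑3‑{(S)‑[3‑(benzyloxy)‑4‑methoxyphenyl](hydroxy)methyl}‑4‑[3‑(benzyloxy)‑4‑methoxybenzyl]oxolan‑2‑one (3,4‑trans) | COc1ccc(C[C@H]2COC(=O)[C@@H]2[C@H](O)c2ccc(OC)c(OCc3ccccc3)c2)cc1OCc1ccccc1
A3 | alternative 2 | (5R)‑5‑[3‑(benzyloxy)‑4‑methoxyphenyl]furan‑2(5H)‑one | O=C1C=C[C@@H](O1)c1ccc(OC)c(OCc2ccccc2)c1
A4 | alternative 2 | (3R,3aS,6aR)‑3‑[3‑(benzyloxy)‑4‑methoxyphenyl]tetrahydro‑1H,3H‑furo[3,4‑c]furan‑1‑one (cis‑fused, aryl on the convex face) | O=C1[C@H]2COC[C@H]2[C@@H](O1)c1ccc(OC)c(OCc2ccccc2)c1
A5 | alternative 3 | (3aR,6aS)‑tetrahydro‑1H,3H‑furo[3,4‑c]furan‑1,3‑dione (meso, cis) | O=C1OC(=O)[C@H]2COC[C@@H]12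
A6 | alternative 3 | (3R,4S)‑4‑[3‑(benzyloxy)‑4‑methoxybenzoyl]oxolane‑3‑carboxylic acid (cis) | OC(=O)[C@H]1COC[C@H]1C(=O)c1ccc(OC)c(OCc2ccccc2)c1
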